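The vessel is closed, stirred and of constant volume, and two earlier runs stand beside the two flasks to be compared.

| setting | delta | gamma | summer | midnight |
|---|---|---|---|---|
| substrate | 2.7 M | 2.7 M | 2.7 M | 2.7 M |
| free catalyst | 3.6 mM | 8.1 mM | 5.4 mM | 5.4 mM |
| temperature | −15 °C | −4 °C |  |  |
| remark | run made earlier | run made earlier | at −20 °C throughout | at 0 °C until 30 h, from then on at −20 °C |
| time |  |  | 2.5 d | 2.5 d |

delta run (percent of the substrate charged)

| time / d | target / % | substrate / % |
|---|---|---|
| 0.250 | 0 | 99 |
| 0.333 | 0 | 103 |
| 0.500 | 4 | 98 |
| 0.833 | 3 | 100 |
| 1.25 | 4 | 96 |
| 2.00 | 7 | 94 |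
| 4.00 | 3 | 85 |

gamma run (percent of the substrate charged)

| time / h | target / % | substrate / % |
|---|---|---|
| 3.00 | 3 | 98 |
| 4.00 | 2 | 96 |
| 6.00 | 4 | 89 |
| 10.0 | 5 | 88 |
| 15.0 | 8 | 82 |
| 25.0 | 13 | 63 |
| 40.0 | 18 | 46 |

(each reading ± 2 percentage points)

- the winner by amount of target, in percent of the substrate charged; "neither" if no more than 2 percentage points parts them (summer / midnight / neither)
- how much target is there at the end, in percent of the substrate charged: summer
- how much target is there at the end, in percent of the substrate charged: midnight

- a species is counted by the substrate in it: one side product counts as two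
- what was read earlier has a scatter of 2 percentage points, one standard deviation
- steps under discussion: substrate + free catalyst -> catalyst intermediate; catalyst intermediate -> free catalyst + target; substrate + target -> side product

Take the main step first. With the binding and release of catalyst taken as steady, they leave one rate to read: the turnover frequency w, target made per catalyst charged per hour. Each side product holds one substrate and one target that was made, so target made = 0.5·(substrate lost + target read). The gamma readings give an average w = 2.89 h⁻¹ up to 15.0 h, with substrate read at 82 %, and 3.00 h⁻¹ up to 40.0 h, with substrate read at 46 %, so these two averages show no fall of w as c(substrate) falls. The last delta reading gives an average of 0.703 h⁻¹. Read from these two scattered averages, the apparent activation energy is 76.2 kJ mol⁻¹, which gives an estimated w = 4.94 h⁻¹ at 0 °C and a cold turnover frequency of 0.349 h⁻¹ at −20 °C. Multiplied by the catalyst charged and the time, w gives an estimate of 4.19 % of target made in summer and 29.6 % made in midnight while warm.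

Now add the side step. It eats target in step with c(substrate)·c(target), so the target left in summer is reckoned below the 4.19 % made. At its last reading, the gamma run held 18 % of target out of 36.0 % made. Scaling that held target by the catalyst charged, and assuming that making and eating keep their ratio between −4 °C and 0 °C, this reckoning puts midnight at about 12.0 % at the change.

The cold stage of midnight is then reckoned to make 2.09 %, so this reckoning puts midnight at 14.1 % before any eating in the cold, more than the 4.19 % made in summer.

The forecast, with “target approaches a plateau near 9–10 % by 30 h”, also names midnight, at 12 % (9 % to 15 %) against 5.2 % (4 % to 6.5 %) for summer.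

Summer ends at 3.92 % of target and midnight at 13.1 %, so midnight leads by 9.2 percentage points.

    substrate + free catalyst → catalyst intermediate (k = 5.80 L mol⁻¹ h⁻¹, Ea = 60.0 kJ mol⁻¹)
    catalyst intermediate → free catalyst + target (k = 8.10 h⁻¹, Ea = 80.0 kJ mol⁻¹)
    substrate + target → side product (k = 0.0350 L mol⁻¹ h⁻¹, Ea = 76.0 kJ mol⁻¹)
    (constants at 0 °C)

The midnight flask ends with 35.7 % of side product, which makes its total target made 30.9 %, against 31.7 % reckoned from w. The same flask read at 10 d is reckoned, with the cold turnover frequency, to have made 44.3 %; its 50.6 % of side product and 16.7 % of target come to 42.0 %.

The earlier runs and the new flask were generated by integration on assumed constants.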